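**Retrosynthetic overview**

- The chain is numbered C1 (benzylic) to C18 (methyl), with the ketone at C5. The free phenol is unveiled last by hydrolysis of an aryl methanesulfonate.
- Key disconnection C7–C8: the C6–C18 tridecyl arm beyond the C5 carbonyl is saturated, unbranched and unfunctionalised. It can therefore be spliced two carbons past the ketone by anodic decarboxylative radical cross-coupling (mixed Kolbe electrolysis) of 8-[4-(methanesulfonyloxy)phenyl]-4-oxooctanoic acid (C1–C7) with dodecanoic acid (C8–C18).
- The γ-keto acid comes from its methyl ester, built at C4–C5 by Pd-catalysed acylation of the alkylzinc bromide of 4-(4-bromobutyl)phenyl methanesulfonate with methyl 4-chloro-4-oxobutanoate.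
- The bromide comes from 4-(4-methoxyphenyl)butan-1-ol (HBr for OH to Br with O-demethylation, then O-mesylation).
- No ring is formed at any stage; the benzene ring is bought and the route only builds the chain.

Key step: step 5

Remark: methyl 4-chloro-4-oxobutanoate is taken as a commercial reagent.

**Route**

Step 1
Reactants: 1 4-(4-methoxyphenyl)butan-1-ol
Product: 2 4-(4-bromobutyl)phenol
Conditions: 48% aq. HBr (excess), reflux, then extractive work-up; the product is kept neutral or acidic and used promptly
Reagents that add atoms: hydrogen bromide, Br
Why: Hot concentrated HBr should convert the primary alcohol into the bromide (SN2 displacement of the protonated hydroxyl) and at the same time cleave the aryl methyl ether by bromide attack on the O-methyl carbon (acidic ether cleavage), the acidic medium keeping the phenol un-ionised so that it cannot alkylate itself with the new bromide.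

Step 2
Reactants: 2 4-(4-bromobutyl)phenol; 3 methanesulfonyl chloride
Product: 4 4-(4-bromobutyl)phenyl methanesulfonate
Conditions: MsCl (1.2 equiv), Et3N (1.5 equiv), CH2Cl2, 0 °C
Reagents that add atoms: methanesulfonyl chloride, CS(=O)(=O)Cl
Why: O-Mesylation of the phenol with MsCl/Et3N (via sulfene or direct substitution at sulfur) is fast at 0 °C while the primary bromide is inert to the amine at this temperature, so the ring is made electron-poor before the organometallic and anodic steps.

Step 3
Reactants: 4 4-(4-bromobutyl)phenyl methanesulfonate; 5 methyl 4-chloro-4-oxobutanoate
Product: 7 methyl 8-[4-(methanesulfonyloxy)phenyl]-4-oxooctanoate, via alkylzinc bromide 6 (not isolated)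
Conditions: Zn dust (1.5 equiv, activated with cat. BrCH2CH2Br and Me3SiCl), LiCl (1.5 equiv), THF, 50 °C; then 5 (1.2 equiv), Pd(PPh3)4 (3 mol%), THF, 0 °C to rt
Reagents that add atoms: methyl 4-chloro-4-oxobutanoate, COC(=O)CCC(=O)Cl
Why: LiCl-assisted insertion of zinc into the primary C–Br bond should give an alkylzinc bromide that tolerates the aryl sulfonate, and Pd-catalysed Negishi acylation (oxidative addition of the acid chloride to zerovalent palladium, transmetalation from zinc, reductive elimination) should deliver the ketone without over-addition and without touching the methyl ester or the aryl mesylate, which does not add to Pd(PPh3)4 at room temperature.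

Step 4
Reactants: 7 methyl 8-[4-(methanesulfonyloxy)phenyl]-4-oxooctanoate
Product: 8 8-[4-(methanesulfonyloxy)phenyl]-4-oxooctanoic acid
Conditions: LiOH·H2O (1.3 equiv), THF/H2O (3:1), 0 °C; then 1 M HCl to pH 2
Reagents that add atoms: lithium hydroxide, [Li+].[OH-]
Why: Saponification of the unhindered methyl ester by hydroxide (acyl–oxygen cleavage, BAc2) is fast at 0 °C whereas cleavage of an aryl methanesulfonate needs hot excess alkali, so the mesylate should survive and acidification should free the γ-keto acid.

Step 5
Reactants: 8 8-[4-(methanesulfonyloxy)phenyl]-4-oxooctanoic acid; 9 dodecanoic acid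
Product: 10 4-(5-oxooctadecyl)phenyl methanesulfonate
Conditions: 9 (ca. 5 equiv), KOH (ca. 5 mol% of total acid), MeOH, 45–50 °C, undivided cell, smooth Pt foil anode and Pt cathode, constant current ca. 0.2 A cm−2, stopped when the electrolyte reaches about pH 8; acidic work-up, chromatography
Reagents that add atoms: dodecanoic acid, CCCCCCCCCCCC(=O)O
Why: Each potassium carboxylate is oxidised at the platinum anode to an acyloxy radical that loses CO2 in the anode layer, and the primary 3-oxoalkyl radical from 8 and the undecyl radical from 9, generated side by side at high local concentration, should combine to the new C7–C8 sigma bond while protons are reduced to hydrogen at the cathode. The closest known reaction type is the mixed (crossed) Kolbe electrolysis of 4-oxoalkanoic acids such as levulinic acid with fatty acids, an established way to long-chain ketones. No ring is closed and no stereocentre is created, so only chemoselectivity is at stake. Cross- over homo-coupling is secured by running the cheap acid 9 in roughly fivefold excess, so that a radical derived from 8 should mostly meet an undecyl partner, and the docosane formed from surplus 9 is separated as a non-polar hydrocarbon. Radical coupling over further oxidation to carbocations (Hofer–Moest path) is secured by both radicals being primary and unbranched at the alpha carbon (the carbonyl carbon lies beta to the radical centre, stabilises no cation, and a 1,2-acyl shift would be degenerate) and by smooth platinum, high current density and an only partly neutralised methanolic electrolyte. The arene is shielded from anodic oxidation by the electron-withdrawing methanesulfonate on the phenol oxygen, and the electrolysis is stopped before the electrolyte turns strongly alkaline so that the sulfonate ester is not solvolysed.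

Step 6
Reactants: 10 4-(5-oxooctadecyl)phenyl methanesulfonate
Product: 11 1-(4-hydroxyphenyl)octadecan-5-one
Conditions: KOH (4 equiv), MeOH/H2O (4:1), reflux, N2; then 1 M HCl
Reagents that add atoms: none
Why: Hot aqueous-methanolic KOH should cleave the aryl methanesulfonate at the S–O bond (alkaline sulfonate ester hydrolysis, by attack at sulfur or through sulfene), the isolated dialkyl ketone being inert to these conditions, and acidification should return the free phenol, which is the target.

**Compound list**

1 | 4-(4-methoxyphenyl)butan-1-ol | COc1ccc(CCCCO)cc1 | starting material
2 | 4-(4-bromobutyl)phenol | Oc1ccc(CCCCBr)cc1 | intermediate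
3 | methanesulfonyl chloride | CS(=O)(=O)Cl | starting material
4 | 4-(4-bromobutyl)phenyl methanesulfonate | CS(=O)(=O)Oc1ccc(CCCCBr)cc1 | intermediate
5 | methyl 4-chloro-4-oxobutanoate | COC(=O)CCC(=O)Cl | starting material
6 | {4-[4-(methanesulfonyloxy)phenyl]butyl}zinc bromide | CS(=O)(=O)Oc1ccc(CCCC[Zn]Br)cc1 | intermediate
7 | methyl 8-[4-(methanesulfonyloxy)phenyl]-4-oxooctanoate | COC(=O)CCC(=O)CCCCc1ccc(OS(C)(=O)=O)cc1 | intermediate
8 | 8-[4-(methanesulfonyloxy)phenyl]-4-oxooctanoic acid | CS(=O)(=O)Oc1ccc(CCCCC(=O)CCC(=O)O)cc1 | intermediate
9 | dodecanoic acid | CCCCCCCCCCCC(=O)O | starting material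
10 | 4-(5-oxooctadecyl)phenyl methanesulfonate | CS(=O)(=O)Oc1ccc(CCCCC(=O)CCCCCCCCCCCCC)cc1 | intermediate
11 | 1-(4-hydroxyphenyl)octadecan-5-one | CCCCCCCCCCCCCC(=O)CCCCc1ccc(O)cc1 | target

**Step count**

Total steps: 6. Longest linear sequence: 6 steps (1 to 11).

**Steps most likely to fail**

1. Step 5 (mixed Kolbe electrolysis). The cross-coupling may be eroded by homo-coupling of the keto-acid radical, by over-oxidation of the radicals to cations that are trapped by methanol, by fouling of the anode with precipitated hydrocarbon, or by slow solvolysis of the mesylate as the electrolyte turns alkaline. Fallback, setting out from 8 and returning at 10: esterification of 8 with N-hydroxyphthalimide (N,N'-diisopropylcarbodiimide, cat. DMAP, CH2Cl2) should give the redox-active ester 1,3-dioxoisoindolin-2-yl 8-[4-(methanesulfonyloxy)phenyl]-4-oxooctanoate F1. Nickel-catalysed decarboxylative alkyl–alkyl coupling of F1 with diundecylzinc (from undecylmagnesium bromide and ZnCl2; NiCl2·glyme, 4,4'-di-tert-butyl-2,2'-bipyridine, THF/DMF, rt) should then form the same C7–C8 bond with a single defined partner instead of a statistical radical pair, giving 10.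

2. Step 3 (zinc insertion and acylation). Zinc insertion may stall, the organozinc may be lost to homo-coupling or protonolysis, and the acid chloride may be consumed by Lewis-acid-promoted opening of THF. Fallback, setting out from 4 and returning at 7: Finkelstein exchange (NaI, acetone, reflux) should give 4-(4-iodobutyl)phenyl methanesulfonate F2. Nickel-catalysed reductive cross-electrophile acylation of F2 with 5 (NiCl2·glyme, 4,4'-di-tert-butyl-2,2'-bipyridine, Mn powder, DMA, 0 °C) should then give 7 without any preformed organometallic and without THF.

3. Step 4 (ester saponification). Hydroxide may begin to cleave the aryl mesylate before the ester is fully consumed, giving a free phenol that would not survive the anode. Fallback, setting out from 4 and returning at 8: the ester stage is bypassed. The alkylzinc bromide 6 is generated as in step 3 and used in the Ni(cod)2/2,2'-bipyridine-catalysed alkylative ring opening of succinic anhydride (4-fluorostyrene as promoter, THF, 0 °C; aqueous HCl work-up), which should give the keto acid 8 directly. No new compound is made on the way (F0).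

**Further compounds**

F1 | step 5 | 1,3-dioxoisoindolin-2-yl 8-[4-(methanesulfonyloxy)phenyl]-4-oxooctanoate | CS(=O)(=O)Oc1ccc(CCCCC(=O)CCC(=O)ON2C(=O)c3ccccc3C2=O)cc1
F2 | step 3 | 4-(4-iodobutyl)phenyl methanesulfonate | CS(=O)(=O)Oc1ccc(CCCCI)cc1
F0 | step 4 | none | none
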